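## Analysis of the target

The target is a 1,2,3,3a,4,5,6,7-octahydroazulene, numbered here C1–C2–C3–C4–C5 in the five-membered ring and C4–C5=C6–C7–C8–C9–C10 in the seven-membered ring. C1 is quaternary (a methyl and the benzylic carbon C1′, which carries isobutyl and the aryl group), C7 carries the 2-hydroxypropan-2-yl group (carbinol carbon C11), and C10 carries a methyl. There are five stereocentres, C1′, C1, C4, C7 and C10, all (R); with the face of the C10 methyl taken as β, the C1 methyl is also β, while H-4, H-10, the C7 side chain and C1′ are α. C1 and C1′ are contiguous, one quaternary and one tertiary benzylic, wedged between the bicycle and an aryl ring with two ortho oxygens, whereas C7 and C10 are remote from them. The sensitive groups are the tertiary alcohol (ionisation), the C5=C6 alkene next to the quaternary centre (acid-induced cyclisation onto the ortho phenol) and the 2,4,6-trihydroxyisophthalaldehyde unit. The synthesis is hard for two reasons: a 5/7 ring system with three ring stereocentres, and a congested C1–C1′ bond whose configurations are not tied to the others by any ring. The strategy rests on one feature: the methyl-bearing carbons C1 and C10 flank the fusion carbons C5 and C4, which is the pattern left when a 4,10-dimethyl decalin 1,4-dien-3-one rearranges photochemically to a hydroazulenone, with C2 as carbonyl and the C7 side chain and its configuration coming from carvone.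

## Retrosynthetic reasoning

**Phenols and formyl groups (28 ⇐ 27 ⇐ 25 ⇐ 24).** The three phenols are unmasked last and the two aryl–CHO bonds are cut just before. The free formylphloroglucinol unit is the most fragile part, and each formyl position lies between two alkoxy groups, so both carbons can go in by directed lithiation under basic conditions that do not touch the tertiary alcohol or the alkene.

**C10–H (24 ⇐ 23 ⇐ 22 ⇐ 21).** The C10–H bond is traced to the C9=C10 alkene of 22 and 23, and that to the tertiary C10 alcohol of 21. The oxygen is the one delivered by the key step. The C11 hydroxyl on the α-face can deliver hydrogen to the α-face of C10. This is left until C1 is quaternary, because the C1 substituent then shields C5=C6 from the same directing group.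

**C2 methylene (21 ⇐ 20 ⇐ 19 ⇐ 18).** The C2–H bonds are traced back to the C2 carbonyl, which is needed only to make C1 nucleophilic. It is removed through the alcohol and a radical deoxygenation, which tolerates the neighbouring quaternary centre.

**C1–C1′ and C1′–C2′ (18 ⇐ 17 ⇐ 9 + 12 + 13).** Both bonds at the benzylic carbon are cut, so that C1′ becomes the formyl carbon of aldehyde 12. Forward, the extended enolate 14 of enone 9 attacks 12 through its α-carbon C1. This makes C1 quaternary and moves the double bond to C5=C6. The carbonate 15 collapses to the o-quinone methide 16, and isobutylmagnesium bromide 13 adds to C1′. Cutting here lets an aldehyde, a small electrophile with no competing elimination, form the quaternary centre, and the phenol comes out already differentiated.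

**Key disconnection (9 ⇐ 8).** The C4–C5 bond is cut and C5–C10 is reconnected, which returns the hydroazulenone 9 to the decalin dienone 8. Decalin C1, C2, C3 and C4 become hydroazulene C4, C3, C2 and C1; C5 to C10 keep their numbers. Forward, one photochemical step forms both rings and the C4 and C10 stereocentres from the single angular stereocentre.

**Decalin (8 ⇐ 7 ⇐ 6 ⇐ 5 ⇐ 2 + 3; 2 ⇐ 1).** The dienone 8 comes from the enone 7 by dehydrogenation. The enone 5 is opened by a Robinson disconnection (decalin C4=C5 by aldol, C1–C10 by Michael) to dihydrocarvone 2 and ethyl vinyl ketone 3. 2 comes from (R)-carvone 1, whose stereocentre becomes C7.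

**Aryl fragment (12 ⇐ 11 ⇐ 10).** The aryl carbonate 12 comes from 2,4,6-trihydroxybenzaldehyde 10, whose formyl group supplies C1′.

## Alternatives that were turned down

**Alternative 1:** C1–C5 and C1′–C2′ are disconnected in one operation. A cycloheptenyl triflate at C5, already carrying C4, C7 and C10 and a (Z)-C1=C1′ styrene on a three-atom tether, would add to zerovalent palladium and undergo 5-exo syn-carbopalladation. The benzylic alkylpalladium, which has no β-hydrogen, would be captured by B-isobutyl-9-borabicyclo[3.3.1]nonane A2 to give the full skeleton A1.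
- For it: C1 and C1′ are made together, their relative configuration follows stereospecifically from the alkene geometry, and C5=C6 arises in place. On the C1/C1′ pair this is stronger than the chosen route, which relies on substrate control at C1′.
- Against it: the insertion must build a quaternary carbon on a trisubstituted alkene bearing a twisted, 2,4,6-trioxygenated aryl group. The facial sense relative to C4 is governed only by a flexible seven-membered ring. The benzylic palladium can slip to an η3-benzyl form and lose its configuration before a slow sp3–sp3 coupling. The substrate (a seven-membered enol triflate with three stereocentres and a geometrically pure styrene) has no short origin.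
- Comparison: the chosen route gives up the stereospecific C1/C1′ link but gets the ring system and three stereocentres in six steps from carvone.

**Alternative 2:** The C1/C1′ pair is taken out as a cyclohexene. Isoprene A4 and (E)-2-methyl-3-(2,4,6-trimethoxyphenyl)acrylaldehyde A5 would combine under a chiral oxazaborolidinium Lewis acid to A3, forming C1–C2 and C1′–C2′. Later ozonolysis of the ring alkene turns one arm into C2–C3 and the other, a methyl ketone, into the isobutyl group; the formyl carbon is C5.
- For it: the quaternary/benzylic stereopair, the weakest point of the chosen route, would come from a suprafacial cycloaddition with catalyst-controlled absolute and geometry-controlled relative configuration. On that point it is clearly stronger.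
- Against it: the dienophile is an electron-rich β-aryl-α-methyl enal shielded by two ortho methoxy groups and the diene is unactivated, so reactivity and regiochemistry are doubtful. The two carbonyl arms must be told apart after ozonolysis. Above all, no part of the hydroazulene exists yet: both rings and C4, C7 and C10 would have to be built under remote control from C1.
- Comparison: the chosen route solves rings and ring stereocentres first and attaches the side chain to a rigid bicycle.

**Alternative 3:** C4–C5 and C6–C7 are disconnected, closing both rings from an open chain. A terminal alkyne on quaternary C1 and a vinylcyclopropane three carbons away would be joined by [Rh(CO)2Cl]2 in an intramolecular [5+2] cycloaddition. The C7–C9 cyclopropane bond opens to give the 1,4-cycloheptadiene A6 with C5=C6, C9=C10 and an ester on C7.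
- For it: the bicyclo[5.3.0] skeleton closes in one reliable step and C5=C6 is formed in place without any deconjugation problem, which is better than the chosen route on that point. The C9=C10 alkene is the same handle the chosen route uses for C10.
- Against it: the C1/C1′ pair must be made beforehand in an open chain, where it is no easier. C4 would be set only by 1,3-induction from C1. C7 depends on an enantiopure cyclopropane and is epimerisable next to the ester. The trisubstituted vinyl group slows the cycloaddition.
- Comparison: it is longer and carries three uncertain stereochemical events, where the chosen route inherits C7 from carvone and C4/C10 from the photochemistry.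

Key step: step 6

Remark: in the key step C10 is trapped by water (aqueous acetic acid) and O-11 is silylated beforehand, so 8 and 9 differ from the bare hydroxy dienone and the 10-acetate only in protecting groups; a C10 acetate is vinylogously β to the C2 carbonyl and would be eliminated during the enolisation of step 9.

## Route

Step 1
Reactants: 1 (R)-carvone
Product: 2 (5R)-dihydrocarvone (C2 epimer mixture)
Conditions: LiBH(s-Bu)3, THF, −78 °C; H2O
Reagents that add atoms: none
Why: Conjugate hydride reduction of the enone by a hindered borohydride; the isopropenyl group and C5 are untouched, and the C2 epimer mixture does not matter because C2 is enolised in step 2.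

Step 2
Reactants: 2 (5R)-dihydrocarvone; 3 ethyl vinyl ketone
Product: 5 10-epi-α-cyperone, via ketol 4 (not isolated)
Conditions: KOH, EtOH, −10 °C to rt; then reflux
Reagents that add atoms: none
Why: Robinson annulation (Michael addition of the more substituted enolate, aldol closure, dehydration), which places the angular methyl trans to the side chain.

Step 3
Reactants: 5 10-epi-α-cyperone
Product: 6 11-hydroxy enone
Conditions: Co(acac)2 (cat.), PhSiH3, O2 (1 atm), THF–i-PrOH, rt
Reagents that add atoms: oxygen, O=O
Why: Mukaiyama hydration: hydrogen-atom transfer to the 1,1-disubstituted alkene gives the tertiary radical, which is oxygenated and reduced to the Markovnikov alcohol; the tetrasubstituted, electron-poor enone alkene does not react.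

Step 4
Reactants: 6 11-hydroxy enone
Product: 7 11-silyloxy enone
Conditions: t-BuMe2SiOTf, 2,6-lutidine, CH2Cl2, −78 to 0 °C
Reagents that add atoms: tert-butyldimethylsilyl triflate, CC(C)(C)[Si](C)(C)OS(=O)(=O)C(F)(F)F
Why: Silyl triflates silylate tertiary alcohols; the ether survives aqueous acetic acid and keeps O-11 distinct from the C10 oxygen introduced in step 6.

Step 5
Reactants: 7 11-silyloxy enone
Product: 8 11-silyloxy decalin 1,4-dien-3-one
Conditions: DDQ, 1,4-dioxane, reflux
Reagents that add atoms: none
Why: DDQ dehydrogenation of a 4-en-3-one under neutral conditions removes hydride from C1 of the enol formed toward C2 and gives the cross-conjugated dienone; C10 is quaternary, so aromatisation is excluded.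

Step 6
Reactants: 8 11-silyloxy decalin 1,4-dien-3-one
Product: 9 10α-hydroxy-11-silyloxy hydroazulen-2-one
Conditions: hν (Hg lamp, Pyrex, λ > 300 nm), AcOH–H2O–1,4-dioxane, N2, rt
Reagents that add atoms: water, O
Why: This is the santonin-type photorearrangement of a 4-methyl cross-conjugated cyclohexadienone in protic acid, the reaction that turns such decalin dienones into 10-oxygenated hydroazulenones. Excitation bonds the two β-carbons of the dienone, decalin C1 and C5 (hydroazulene C4–C5), to give a cyclopropane-bridged oxyallyl zwitterion; this bond closes the five-membered ring as a bicyclo[3.1.0]hexane. Protonation on oxygen gives a cyclopropylcarbinyl cation at the methyl-bearing carbon (hydroazulene C1), and the cyclopropane bond C5–C10 breaks so that the charge moves to tertiary C10; this 1,2-shift enlarges former ring B by one carbon to the seven-membered ring, and water takes the cation. Ketonisation of the resulting dienol gives the C1=C5 enone. The C4 configuration is dictated by the angular methyl: in the bicyclo[3.1.0] intermediate the C10 methyl must lie on the side of the five-membered ring and H-4 on the other, so H-4 ends anti to the methyl and cis to the C7 side chain. Water attacks C10 anti to the departing C5 bond, which puts the hydroxyl on the face of H-4 (α) and leaves the methyl β. The step needs the hydroazulene channel in preference to the lumiketone and spiro channels; the acidic medium and the methyl on the carbon that becomes C1, which stabilises the cation that opens toward C10, secure this. The product enone absorbs in the same region, so the irradiation is stopped short of full conversion.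

Step 7
Reactants: 10 2,4,6-trihydroxybenzaldehyde
Product: 11 2-hydroxy-4,6-bis(methoxymethoxy)benzaldehyde
Conditions: MeOCH2Cl (2.1 equiv), i-Pr2NEt, CH2Cl2, 0 °C
Reagents that add atoms: chloromethyl methyl ether, COCCl
Why: Phenol O-alkylation; after the para and one ortho hydroxyl have reacted, the last ortho hydroxyl is held in a hydrogen bond to the formyl oxygen and is left free.

Step 8
Reactants: 11 2-hydroxy-4,6-bis(methoxymethoxy)benzaldehyde
Product: 12 tert-butyl 2-formyl-3,5-bis(methoxymethoxy)phenyl carbonate
Conditions: Boc2O, i-Pr2NEt, DMAP (cat.), THF, rt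
Reagents that add atoms: di-tert-butyl dicarbonate, CC(C)(C)OC(=O)OC(=O)OC(C)(C)C
Why: DMAP-catalysed O-acylation of the phenol; the aryl carbonate is the internal acyl donor that later turns the benzylic alkoxide into a leaving group.

Step 9
Reactants: 9 10α-hydroxy-11-silyloxy hydroazulen-2-one; 12 aryl carbonate aldehyde; 13 isobutylmagnesium bromide
Product: 17 C1-alkylated hydroazulen-2-one (C5=C6; free ortho phenol; 1′S), via dipotassium dienolate 14 (not isolated), via benzylic carbonate 15 (not isolated), via o-quinone methide 16 (not isolated)
Conditions: KOtBu (2.2 equiv), THF, 0 °C; MgBr2·OEt2, −78 °C; 12; then 13 (3 equiv), −78 to −10 °C; H2O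
Reagents that add atoms: none
Why: This is a deconjugative aldol of an extended enolate coupled to the o-OBoc-salicylaldehyde/o-quinone methide cascade: the C10 alkoxide can reach H-6 through a six-membered transition state but not H-4, and an oxido group on C10 disfavours the ring-fusion dienolate, so enolisation runs to C6 and C1 attacks the aldehyde on the face of H-4, away from the C4–C10 bond. Boc transfer from the phenol to the aldolate makes the addition irreversible, and on warming the phenoxide expels tert-butyl carbonate to give 16, which has no hydrogen on C1 and cannot tautomerise. With the C1 methyl eclipsing the exocyclic C=C (A(1,3) strain) the two faces of C1′ are flanked by C2 and by C5/C6, and the Grignard reagent, held by the C2 carbonyl oxygen, adds in conjugate fashion from the C2 side, which gives the (S)-configuration at C1′.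

Step 10
Reactants: 17 C1-alkylated hydroazulen-2-one (free phenol)
Product: 18 tris(methoxymethyl) ether
Conditions: MeOCH2Cl, K2CO3, acetone, rt
Reagents that add atoms: chloromethyl methyl ether, COCCl
Why: Phenoxide O-alkylation; under carbonate the phenol, which may rest as its cyclic hemiketal with the C2 ketone, reacts through the open phenoxide, and the tertiary C10 alcohol is not deprotonated.

Step 11
Reactants: 18 tris(methoxymethyl) ether ketone
Product: 19 C2 alcohol
Conditions: LiAlH4, THF, 0 °C; H2O
Reagents that add atoms: none
Why: Hydride reduction of the hindered cyclopentanone; the new C2 centre is removed in step 13, so its configuration is immaterial.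

Step 12
Reactants: 19 C2 alcohol
Product: 20 C2 O-phenyl thiocarbonate
Conditions: PhOC(S)Cl, pyridine, DMAP, CH2Cl2, rt
Reagents that add atoms: O-phenyl chlorothionoformate, S=C(Cl)Oc1ccccc1
Why: Acylation of the secondary alcohol; the tertiary C10 hydroxyl does not react under these conditions.

Step 13
Reactants: 20 C2 O-phenyl thiocarbonate
Product: 21 C2-deoxy compound
Conditions: Bu3SnH, AIBN (cat.), toluene, 100 °C
Reagents that add atoms: none
Why: Barton–McCombie deoxygenation; the C2 radical cannot undergo a 1,2-vinyl shift because the cyclopropylcarbinyl intermediate would be a bicyclo[2.1.0]pentane, so it is simply reduced.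

Step 14
Reactants: 21 C2-deoxy tertiary alcohol
Product: 22 C9=C10 alkene
Conditions: POCl3, pyridine, 0 to 50 °C
Reagents that add atoms: none
Why: E2 dehydration through the dichlorophosphate; H-4 is syn to the C10 oxygen and cannot become anti-periplanar to it, whereas the ring hydrogen H-9β can, so the elimination should run into the ring toward C9 and give the more substituted (Zaitsev) alkene without touching the C4 stereocentre.

Step 15
Reactants: 22 C9=C10 alkene
Product: 23 C11 alcohol with C9=C10
Conditions: Bu4NF, THF, 50 °C
Reagents that add atoms: none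
Why: Fluoride cleavage of the tertiary silyl ether frees the hydroxyl needed as directing group; the methoxymethyl ethers and both alkenes are inert to fluoride.

Step 16
Reactants: 23 C11 alcohol with C9=C10
Product: 24 10α-H hydroazulene
Conditions: H2 (1 atm), [Ir(cod)(PCy3)(py)]PF6 (5 mol %), CH2Cl2, 0 °C to rt
Reagents that add atoms: none
Why: Hydroxyl-directed hydrogenation: iridium bound to the C11 hydroxyl on the α-face adds hydrogen from that face, so C10 receives H α and keeps its methyl β. The same hydroxyl is homoallylic to C5=C6, but the α-face of that alkene is covered by the aryl(isobutyl)methyl group on the adjacent quaternary C1.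

Step 17
Reactants: 24 10α-H hydroazulene
Product: 25 mono-aldehyde
Conditions: n-BuLi (3 equiv), TMEDA, THF, 0 °C; DMF, −78 °C to rt; H2O
Reagents that add atoms: N,N-dimethylformamide, CN(C)C=O
Why: Directed ortho-metalation: after alkoxide formation the aryl position between two methoxymethoxy groups is lithiated and formylated by DMF.

Step 18
Reactants: 25 mono-aldehyde
Product: 27 dialdehyde, via α-amino alkoxide 26 (not isolated)
Conditions: LiN(Me)CH2CH2NMe2, THF, −20 °C; n-BuLi, 0 °C; DMF; H2O
Reagents that add atoms: N,N-dimethylformamide, CN(C)C=O
Why: The aldehyde is protected in the flask as its α-amino alkoxide (Comins), the last aryl C–H between two methoxymethoxy groups is lithiated and formylated, and work-up releases both aldehydes.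

Step 19
Reactants: 27 dialdehyde
Product: 28 target
Conditions: HCl (1 M), MeOH–THF, rt
Reagents that add atoms: none
Why: Acid-catalysed acetal exchange removes the three phenolic methoxymethyl ethers, which are activated by the ortho and para formyl groups and cleave under conditions mild enough for the tertiary alcohol and the C5=C6 alkene.

## Compound list

1 | (R)-carvone | CC1=CC[C@H](CC1=O)C(C)=C | starting material
2 | (5R)-dihydrocarvone, (5R)-2-methyl-5-(prop-1-en-2-yl)cyclohexanone, C2 epimer mixture | CC1CC[C@H](CC1=O)C(C)=C | intermediate
3 | ethyl vinyl ketone (pent-1-en-3-one) | CCC(=O)C=C | starting material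
4 | ketol: 5-hydroxy-4,10-dimethyl-7-(prop-1-en-2-yl)decalin-3-one, 10-methyl trans to the C7 side chain, C4 and C5 not defined | CC1C(=O)CC[C@@]2(C)CC[C@@H](C(C)=C)CC12O | intermediate (not isolated)
5 | 10-epi-α-cyperone, (4aR,7R)-1,4a-dimethyl-7-(prop-1-en-2-yl)-4,4a,5,6,7,8-hexahydronaphthalen-2(3H)-one | CC1=C2C[C@H](C(C)=C)CC[C@]2(C)CCC1=O | intermediate
6 | (4aR,7R)-7-(2-hydroxypropan-2-yl)-1,4a-dimethyl-4,4a,5,6,7,8-hexahydronaphthalen-2(3H)-one | CC1=C2C[C@H](C(C)(C)O)CC[C@]2(C)CCC1=O | intermediate
7 | tert-butyldimethylsilyl ether of 6 | CC1=C2C[C@H](C(C)(C)O[Si](C)(C)C(C)(C)C)CC[C@]2(C)CCC1=O | intermediate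
8 | (4aR,7R)-7-[2-(tert-butyldimethylsilyloxy)propan-2-yl]-1,4a-dimethyl-5,6,7,8-tetrahydronaphthalen-2(4aH)-one (key-step precursor) | CC1=C2C[C@H](C(C)(C)O[Si](C)(C)C(C)(C)C)CC[C@]2(C)C=CC1=O | intermediate
9 | hydroazulen-2-one with C1=C5, 1-methyl, 4α-H, 7α-C(Me)2OSi(t-Bu)Me2, 10α-hydroxy, 10β-methyl (key-step product) | CC1=C2C[C@H](C(C)(C)O[Si](C)(C)C(C)(C)C)CC[C@](C)(O)[C@H]2CC1=O | intermediate
10 | 2,4,6-trihydroxybenzaldehyde | O=Cc1c(O)cc(O)cc1O | starting material
11 | 2-hydroxy-4,6-bis(methoxymethoxy)benzaldehyde | O=Cc1c(O)cc(OCOC)cc1OCOC | intermediate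
12 | tert-butyl 2-formyl-3,5-bis(methoxymethoxy)phenyl carbonate | O=Cc1c(OC(=O)OC(C)(C)C)cc(OCOC)cc1OCOC | intermediate
13 | isobutylmagnesium bromide | CC(C)C[Mg]Br | starting material
14 | dipotassium salt of the C2/C6 dienolate and C10 alkoxide of 9 | [K+].[K+].CC1=C([O-])C[C@H]2C1=C[C@H](C(C)(C)O[Si](C)(C)C(C)(C)C)CC[C@]2(C)[O-] | intermediate (not isolated)
15 | aldol adduct after Boc transfer: C1′ tert-butyl carbonate, bromomagnesium phenoxide and C10 alkoxide (C1′ not defined) | CC(C)(C)OC(=O)OC(c1c(O[Mg]Br)cc(OCOC)cc1OCOC)[C@@]1(C)C(=O)C[C@H]2C1=C[C@H](C(C)(C)O[Si](C)(C)C(C)(C)C)CC[C@]2(C)O[Mg]Br | intermediate (not isolated)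
16 | o-quinone methide with C1′ as exocyclic methide carbon on quaternary C1 | O=C3C=C(OCOC)C=C(OCOC)C3=C[C@@]1(C)C(=O)C[C@H]2C1=C[C@H](C(C)(C)O[Si](C)(C)C(C)(C)C)CC[C@]2(C)O[Mg]Br | intermediate (not isolated)
17 | hydroazulen-2-one with C5=C6, 1β-methyl, 1α-[(1S)-1-(2-hydroxy-4,6-bis(methoxymethoxy)phenyl)-3-methylbutyl], 4α-H, 7α-C(Me)2OSi(t-Bu)Me2, 10α-OH, 10β-methyl | CC(C)C[C@@H](c1c(O)cc(OCOC)cc1OCOC)[C@@]1(C)C(=O)C[C@H]2C1=C[C@H](C(C)(C)O[Si](C)(C)C(C)(C)C)CC[C@]2(C)O | intermediate
18 | 2,4,6-tris(methoxymethoxy)phenyl analogue of 17 | CC(C)C[C@@H](c1c(OCOC)cc(OCOC)cc1OCOC)[C@@]1(C)C(=O)C[C@H]2C1=C[C@H](C(C)(C)O[Si](C)(C)C(C)(C)C)CC[C@]2(C)O | intermediate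
19 | C2 alcohol of 18 (C2 not defined) | CC(C)C[C@@H](c1c(OCOC)cc(OCOC)cc1OCOC)[C@@]1(C)C(O)C[C@H]2C1=C[C@H](C(C)(C)O[Si](C)(C)C(C)(C)C)CC[C@]2(C)O | intermediate
20 | C2 O-phenyl thiocarbonate of 19 | CC(C)C[C@@H](c1c(OCOC)cc(OCOC)cc1OCOC)[C@@]1(C)C(OC(=S)Oc3ccccc3)C[C@H]2C1=C[C@H](C(C)(C)O[Si](C)(C)C(C)(C)C)CC[C@]2(C)O | intermediate
21 | C2-methylene compound: 10α-hydroxy, 11-silyloxy, C5=C6 | CC(C)C[C@@H](c1c(OCOC)cc(OCOC)cc1OCOC)[C@@]1(C)CC[C@H]2C1=C[C@H](C(C)(C)O[Si](C)(C)C(C)(C)C)CC[C@]2(C)O | intermediate
22 | 5,9-diene (C5=C6 and C9=C10), 11-silyloxy | CC(C)C[C@@H](c1c(OCOC)cc(OCOC)cc1OCOC)[C@@]1(C)CC[C@H]2C1=C[C@H](C(C)(C)O[Si](C)(C)C(C)(C)C)CC=C2C | intermediate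
23 | 5,9-diene with free C11 hydroxyl | CC(C)C[C@@H](c1c(OCOC)cc(OCOC)cc1OCOC)[C@@]1(C)CC[C@H]2C1=C[C@H](C(C)(C)O)CC=C2C | intermediate
24 | tris(methoxymethyl) ether of the bis-deformyl target (10α-H, 10β-methyl) | CC(C)C[C@@H](c1c(OCOC)cc(OCOC)cc1OCOC)[C@@]1(C)CC[C@H]2C1=C[C@H](C(C)(C)O)CC[C@H]2C | intermediate
25 | mono-aldehyde of 24 (3-formyl-2,4,6-tris(methoxymethoxy)phenyl) | CC(C)C[C@@H](c1c(OCOC)c(C=O)c(OCOC)cc1OCOC)[C@@]1(C)CC[C@H]2C1=C[C@H](C(C)(C)O)CC[C@H]2C | intermediate
26 | dilithium α-amino alkoxide of 25 with lithium N,N,N′-trimethylethylenediamide (C11 alkoxide) | [Li+].[Li+].CC(C)C[C@@H](c1c(OCOC)c(C([O-])N(C)CCN(C)C)c(OCOC)cc1OCOC)[C@@]1(C)CC[C@H]2C1=C[C@H](C(C)(C)[O-])CC[C@H]2C | intermediate (not isolated)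
27 | tris(methoxymethyl) ether of the target | CC(C)C[C@@H](c1c(OCOC)c(C=O)c(OCOC)c(C=O)c1OCOC)[C@@]1(C)CC[C@H]2C1=C[C@H](C(C)(C)O)CC[C@H]2C | intermediate
28 | 5-[(1R)-1-[(1R,3aR,4R,7R)-7-(2-hydroxypropan-2-yl)-1,4-dimethyl-1,2,3,3a,4,5,6,7-octahydroazulen-1-yl]-3-methylbutyl]-2,4,6-trihydroxybenzene-1,3-dicarbaldehyde | CC(C)C[C@@H](c1c(O)c(C=O)c(O)c(C=O)c1O)[C@@]1(C)CC[C@H]2C1=C[C@H](C(C)(C)O)CC[C@H]2C | target

## Step count and least certain steps

Total: 19 steps. Longest linear sequence: 17 steps (steps 1–6 and 9–19).

**Step 6 (key step).** The most likely problems are capture of the C10 cation by acetic acid in competition with water, slow loss of the silyl ether in the aqueous acid, and secondary photolysis of the product enone on over-irradiation. All three lower the amount of 9 without changing the skeleton. Fallback, from 8 back to 9: irradiate in glacial acetic acid, where acetate capture is the normal outcome and the silyl ether is safe, to give the 10-acetate F1. Base hydrolysis of F1 is avoided because it would eliminate. Instead i-Bu2AlH reduces the ketone and cleaves the ester to the allylic diol F2, and MnO2 reoxidises the allylic alcohol to 9.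

**Step 9.** The most likely failure is enolisation toward the ring-fusion carbon C4 instead of C6, or vinylogous retro-aldol opening of the seven-membered ring by the C10 alkoxide before the enone is enolised. The first scrambles C4 and sends the aldol through the wrong dienolate; the second destroys the bicycle. The regiochemistry rests on an internal-base and charge argument. Independently, the facial selectivity of the Grignard addition at C1′ rests on substrate control alone, and erosion there would call for separation of C1′ epimers at the stage of 17. Fallback, from 7 back to 14, makes the dienolate without any choice of proton. In the decalin only C6 can be deprotonated at the γ-position, so t-BuMe2SiOTf/Et3N gives the extended silyl dienol ether F3; mCPBA hydroxylates it at C6 to the 6-hydroxy enone F4, and Ac2O gives the 6-acetate F5. DDQ then gives the 6-acetoxy dienone F6, and irradiation as in step 6 gives the 6-acetoxy hydroazulenone F7. Samarium diiodide in THF–MeOH cleaves the γ-acetoxy enone reductively, and kinetic protonation at C1 gives the β,γ-unsaturated ketone F8 with C5=C6 in place. KN(SiMe3)2 (2 equiv, −78 °C) removes the hydroxyl proton and the doubly activated H-1 and gives 14, which is taken on as in step 9.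

**Step 14.** Two processes threaten it. Ionisation at C10 (E1) instead of anti elimination would remove H-4, bring the new double bond into conjugation with C5=C6 and erase the C4 centre. Loss of regiocontrol, with elimination toward the C10 methyl group instead of C9, would place the double bond one bond further from the directing hydroxyl and weaken the facial control of step 16. Fallback, from 21 back to 24, avoids elimination altogether. 21 is acylated with methyl chlorooxoacetate/DMAP to the tertiary methyl oxalate F9. Bu3SnH/AIBN reduces F9 to the 10-deoxy silyl ether F10, with hydrogen-atom transfer expected on the α-face opposite C3 but less securely than in the directed hydrogenation. Bu4NF then gives 24.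

**Step 16.** The risk is competing saturation of C5=C6, to which the same hydroxyl is homoallylic and therefore closer than to C9=C10; over-reduction would be difficult to reverse. Fallback, from 21 back to 24: bypass the alkene by the radical deoxygenation through F9 and F10 described for step 14; no further compound is made (F0).

## Further compounds

F1 | step 6 | 10-acetate of 9 (10α-acetoxy-11-silyloxy hydroazulen-2-one) | CC1=C2C[C@H](C(C)(C)O[Si](C)(C)C(C)(C)C)CC[C@](C)(OC(C)=O)[C@H]2CC1=O
F2 | step 6 | C2,C10-diol (allylic alcohol at C2, C2 not defined) | CC1=C2C[C@H](C(C)(C)O[Si](C)(C)C(C)(C)C)CC[C@](C)(O)[C@H]2CC1O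
F3 | step 9 | 3-silyloxy-3,5-diene (extended silyl dienol ether of 7) | CC1=C(O[Si](C)(C)C(C)(C)C)CC[C@@]2(C)CC[C@@H](C(C)(C)O[Si](C)(C)C(C)(C)C)C=C12
F4 | step 9 | 6-hydroxy derivative of 7 (C6 not defined) | CC1=C2C(O)[C@H](C(C)(C)O[Si](C)(C)C(C)(C)C)CC[C@]2(C)CCC1=O
F5 | step 9 | 6-acetoxy derivative of 7 | CC1=C2C(OC(C)=O)[C@H](C(C)(C)O[Si](C)(C)C(C)(C)C)CC[C@]2(C)CCC1=O
F6 | step 9 | 6-acetoxy derivative of 8 | CC1=C2C(OC(C)=O)[C@H](C(C)(C)O[Si](C)(C)C(C)(C)C)CC[C@]2(C)C=CC1=O
F7 | step 9 | 6-acetoxy derivative of 9 | CC1=C2C(OC(C)=O)[C@H](C(C)(C)O[Si](C)(C)C(C)(C)C)CC[C@](C)(O)[C@H]2CC1=O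
F8 | step 9 | β,γ-unsaturated ketone: hydroazulen-2-one with C5=C6 and H on C1 (C1 not defined) | CC1C(=O)C[C@H]2C1=C[C@H](C(C)(C)O[Si](C)(C)C(C)(C)C)CC[C@]2(C)O
F9 | step 14 | C10 methyl oxalate of 21 | CC(C)C[C@@H](c1c(OCOC)cc(OCOC)cc1OCOC)[C@@]1(C)CC[C@H]2C1=C[C@H](C(C)(C)O[Si](C)(C)C(C)(C)C)CC[C@]2(C)OC(=O)C(=O)OC
F10 | step 14 | 10-deoxy compound, tert-butyldimethylsilyl ether of 24 | CC(C)C[C@@H](c1c(OCOC)cc(OCOC)cc1OCOC)[C@@]1(C)CC[C@H]2C1=C[C@H](C(C)(C)O[Si](C)(C)C(C)(C)C)CC[C@H]2C
F0 | step 16 | none | none
A1 | alternative 1 | trimethoxyphenyl hydroazulene with C11 triethylsilyl ether (full carbon skeleton) | CC(C)C[C@@H](c1c(OC)cc(OC)cc1OC)[C@@]1(C)CC[C@H]2C1=C[C@H](C(C)(C)O[Si](CC)(CC)CC)CC[C@H]2C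
A2 | alternative 1 | B-isobutyl-9-borabicyclo[3.3.1]nonane | CC(C)CB1C2CCCC1CCC2
A3 | alternative 2 | 6-aryl-1,4-dimethylcyclohex-3-ene-1-carbaldehyde | O=C[C@]1(C)CC=C(C)C[C@H]1c1c(OC)cc(OC)cc1OC
A4 | alternative 2 | isoprene | C=CC(C)=C
A5 | alternative 2 | (E)-2-methyl-3-(2,4,6-trimethoxyphenyl)acrylaldehyde | O=C/C(C)=C/c1c(OC)cc(OC)cc1OC
A6 | alternative 3 | ethyl ester of the bicyclo[5.3.0]deca-5,9-diene | CC(C)C[C@@H](c1c(OC)cc(OC)cc1OC)[C@@]1(C)CC[C@H]2C1=C[C@H](C(=O)OCC)CC=C2C
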